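**The leftover.** I started from what a flask still holds at the end: by-product left over has not yet become side product. Each addition of partner gives one by-product and the trapping of by-product takes one, so side product equals by-product made less by-product left. Partner that decays makes no by-product.

    starting material + partner → mono adduct + by-product (k1 = 1.8 × 10⁻⁴ M⁻¹ s⁻¹)
    partner + mono adduct → bis adduct + by-product (k2 = 4.7 × 10⁻⁴ M⁻¹ s⁻¹)
    partner + bis adduct → triple product + by-product (k3 = 8.7 × 10⁻⁵ M⁻¹ s⁻¹)
    partner + triple product → tetra adduct + by-product (k4 = 3.7 × 10⁻⁶ M⁻¹ s⁻¹)
    partner → decomposed reagent (k5 = 1.9 × 10⁻⁵ s⁻¹)
    starting material + by-product → side product (k6 = 4.3 × 10⁻⁴ M⁻¹ s⁻¹)

all flasks: time 2.5 d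

| run | starting material | partner | remark |
|---|---|---|---|
| summer | 0.20 M | 1.10 equiv (fed, over 40 h) | all else is in the flask from the start; the feed brings no volume worth counting |
| midnight | 0.20 M (fed, over 40 h) | 1.10 equiv | all else is in the flask from the start; the feed brings no volume worth counting |
| autumn | 0.20 M | 1.10 equiv | everything together at the start |

- the flask that comes out highest in amount of side product, in percent of the starting material charged; "all alike" if 1.5 percentage points covers them all (summer / midnight / autumn / all alike)
- amount of side product at the end, in percent of the starting material charged, summer
- amount of side product at the end, in percent of the starting material charged, midnight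
- amount of side product at the end, in percent of the starting material charged, autumn

**First extreme.** Suppose partner met the whole charge of starting material throughout. Partner then falls pseudo-first-order, and the first addition outruns decay by the working ratio 1.89. Held through the run, that split makes 72.0% of the charge as by-product, and I called this the working yield: the charged equivalents times the part of partner that works.

**Second extreme.** Suppose partner met no starting material. It would then decay entirely, and the working yield would be nil.

**Between them.** Autumn has the whole charge in at the start and summer feeds partner into it, so I placed both under the working yield, near the first extreme. Because the midnight feed lasts 7.9 lifetimes of partner reckoned against everything charged, midnight's partner meets a thin c(starting material), so I placed midnight far lower. My reckoning stopped at that order, with no figure for each flask.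

**The forecast.** It named autumn, with 55% for summer (50% to 60%), 33% for midnight (28% to 38%) and 59% for autumn (54% to 64%). Its grounds ended: “Autumn is highest, but only narrowly ahead of summer.”

**The outcome.** The run put autumn highest, with 57.8%, against 55.4% for summer and 31.8% for midnight. The autumn figure moves by 5 points at 0.824 equiv or 1.47 equiv of partner. Autumn ended with 0.0277 M of by-product, which is 13.8% of the charge, and the working yield less that is 58.2%. Midnight ended with 0.156 M of decomposed reagent, 0.0799 M above the working ratio's share, and taking that excess off the working yield leaves 32.0%.

The constants are those of an exercise; the rest is arithmetic.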